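Readings and results are simulated for an exercise, and the scatter is random.

Late times are the question here, so the reckoning starts from the last reading of Tuesday's run, which is this same flask followed to 2.50 d.

- Tuesday's: D 0.10 M; J 0.060 M; the very flask that is asked about, followed so far
- flask: D 0.10 M; J 0.0600 M; time 15 d

- Tuesday's (time / d: D / %, L / %, Q / %): 0.250: 92, 5, 5; 0.625: 90, 6, 7; 1.25: 76, 10, 9; 2.08: 63, 10, 22; 2.50: 61, 12, 27

(standard deviation of a reading: 2 percentage points)

- as a solid, counted per litre of solution: J
- the numbers in the tables scatter with a standard deviation of 2 percentage points
- at the start none of J is in solution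
- the reaction counts as stopped when no species that holds the D changes by six tenths of a point or more over the second half of the time

- at 15 d, what has stopped the reaction, if anything has (for what has run out or reacted, a solid counts together with what of it has only dissolved) (forward and back rates have come level / all of D has reacted / it is still moving / X has run out first)
- part of the D gone at 15 d
- the L standing at 15 d, as a percentage of the D charged
- the Q standing at 15 d, as a percentage of the D charged

Two amounts are held against each other: the J charged, 0.060 M, and the D lost by that reading, 0.0390 M. Assuming one X per D lost, the D lost is less than the J charged, which leaves 0.0210 M of reagent in hand. Yet the fall of D, as a fraction of the charge, goes from 0.157 d⁻¹ to 0.0476 d⁻¹ over the last two intervals, though each reading carries 2 percentage points. This reckoning therefore reads the slowing as forward and back rates coming level, and carries the mass-action quotient (reaction quotient), with the reagent in hand counted as dissolved X: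

K_q = (c(L) + c(Q)) / (c(D) c(X)) = 30.4 L mol⁻¹

Held at that value, the flask stays near that reading: 39.0% of D gone, L 12%, Q 27%.

The forecast differs: X has run out first, with 60% of D gone, L 0.5% and Q 59.5%. Its ground: “It runs out near 4.6 d, with D stranded at about 40%.”

The flask gives forward and back rates have come level, with 39.8% of D gone, L 10.5% and Q 29.3%.

    D + X ⇌ L (K = 8.60 L mol⁻¹, k = 3.90 × 10⁻⁴ L mol⁻¹ s⁻¹)
    J ⇌ X, rate k2*(cs2 - [X]) while solid is left; crystals form when [X] > cs2 (solubility = 30.0 mM, k = 2.30 × 10⁻⁵ s⁻¹)
    D + X ⇌ Q (K = 24.0 L mol⁻¹, k = 1.70 × 10⁻⁴ L mol⁻¹ s⁻¹)

On the path to L the backward turnover is 98% of the forward one, and 34% of the charged X is still there at the end. For a neighbour flask charged with 0.17 M of D and the same J, K_q gives the D lost, x, as the smaller root of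

K_q = x / ((c(D) − x)(c(J) − x)), with c(D) and c(J) the charges of that flask; the two charges and the reciprocal of K_q sum to s = 0.263 M

so x = 0.0473 M, or 27.8% of its charge. That flask stands at 28.2% gone.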